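**Retrosynthetic overview**

- Endgame: the phenol (PMB ether) and the acetyl group (dioxolane) are unmasked last. Before that the angelate is put on O–C3 and the acetate on the side-chain CH2O, whose carbon is grown from a C1'–B bond by one-carbon boronate homologation and oxidation.
- Feature on which the strategy rests: in the dihydrofuran ring of the 2,3-dihydrobenzofuran, C2 carries the ring oxygen O1, the carbinol carbon C3 and the alkene carbon C1' (benzofuran numbering, C1' on C2). This is the pattern left when the oxygen-bearing carbon of an aryloxyallene adds to an ortho formyl group while the central allene carbon takes up boron.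
- Key disconnection: C2–C3, formed together with the dihydrofuran ring (the only ring made; the benzene ring is bought) and both stereocentres, by a copper–boryl cyclization of an ortho-formyl aryl allenyl ether with bis(pinacolato)diboron.
- The allenyl ether aldehyde comes from 2,4-dihydroxyacetophenone by C5 bromination, 4-O-propargylation, PMB and ketal protection, propargyl-to-allenyl isomerization and bromine-to-formyl exchange.

Key step: step 7

Remark (assumption): the sense of induction of the bisphosphine in the tethered transition state cannot be derived from the intermolecular cases; (S,S)-Ph-BPE is written, and its commercially available antipode would be used instead if the first run gives the (2S,3S) series.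

**Route**

Step 1
Reactants: 1 2,4-dihydroxyacetophenone
Product: 2 1-(5-bromo-2,4-dihydroxyphenyl)ethan-1-one
Conditions: Br2 (1.0 equiv), AcOH, 15 °C to rt
Reagents that add atoms: bromine, BrBr
Why: Electrophilic aromatic bromination; C5 is ortho to the free 4-OH, para to the chelated 2-OH and less hindered than C3 between the two hydroxyls, so one equivalent of bromine should give the 5-bromide.

Step 2
Reactants: 2 1-(5-bromo-2,4-dihydroxyphenyl)ethan-1-one, 3 3-bromoprop-1-yne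
Product: 4 1-[5-bromo-2-hydroxy-4-(prop-2-yn-1-yloxy)phenyl]ethan-1-one
Conditions: K2CO3 (1.1 equiv), acetone, 50 °C
Reagents that add atoms: 3-bromoprop-1-yne (compound 3), BrCC#C
Why: Williamson ether synthesis; the 4-OH is the more acidic phenol and is not held in the hydrogen bond to the acetyl carbonyl, so mild carbonate base should alkylate it selectively.

Step 3
Reactants: 4 1-[5-bromo-2-hydroxy-4-(prop-2-yn-1-yloxy)phenyl]ethan-1-one
Product: 5 1-{5-bromo-2-[(4-methoxyphenyl)methoxy]-4-(prop-2-yn-1-yloxy)phenyl}ethan-1-one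
Conditions: 4-methoxybenzyl chloride (1.3 equiv), K2CO3, Bu4NI (cat.), DMF, 60 °C
Reagents that add atoms: 4-methoxybenzyl chloride, COc1ccc(CCl)cc1
Why: Williamson etherification of the chelated phenol under more forcing carbonate/DMF conditions, which the aryl propargyl ether and the aryl bromide tolerate.

Step 4
Reactants: 5 1-{5-bromo-2-[(4-methoxyphenyl)methoxy]-4-(prop-2-yn-1-yloxy)phenyl}ethan-1-one
Product: 6 2-{5-bromo-2-[(4-methoxyphenyl)methoxy]-4-(prop-2-yn-1-yloxy)phenyl}-2-methyl-1,3-dioxolane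
Conditions: Me3SiOCH2CH2OSiMe3 (3 equiv), Me3SiOSO2CF3 (5 mol%), CH2Cl2, −20 °C; pyridine quench
Reagents that add atoms: 1,2-bis(trimethylsilyloxy)ethane, C[Si](C)(C)OCCO[Si](C)(C)C
Why: Noyori ketalization, an aprotic low-temperature acetalization driven by formation of hexamethyldisiloxane, which should spare the acid-sensitive PMB aryl ether.

Step 5
Reactants: 6 2-{5-bromo-2-[(4-methoxyphenyl)methoxy]-4-(prop-2-yn-1-yloxy)phenyl}-2-methyl-1,3-dioxolane
Product: 7 2-{5-bromo-2-[(4-methoxyphenyl)methoxy]-4-(propa-1,2-dien-1-yloxy)phenyl}-2-methyl-1,3-dioxolane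
Conditions: KOtBu (0.3 equiv), THF, 0 °C to rt
Reagents that add atoms: none
Why: Base-mediated propargyl-to-allenyl prototropic isomerization, the standard preparation of aryloxyallenes; ketal, PMB ether and aryl bromide are inert to catalytic tert-butoxide.

Step 6
Reactants: 7 2-{5-bromo-2-[(4-methoxyphenyl)methoxy]-4-(propa-1,2-dien-1-yloxy)phenyl}-2-methyl-1,3-dioxolane
Product: 10 4-[(4-methoxyphenyl)methoxy]-5-(2-methyl-1,3-dioxolan-2-yl)-2-(propa-1,2-dien-1-yloxy)benzaldehyde, via arylmagnesium chloride 8 (not isolated), via magnesium hemiaminal alkoxide 9 (not isolated)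
Conditions: iPrMgCl·LiCl (1.3 equiv), THF, 0 °C to rt; DMF (3 equiv), 0 °C; pH 7 aqueous work-up
Reagents that add atoms: N,N-dimethylformamide, CN(C)C=O
Why: Bromine–magnesium exchange assisted by the ortho alkoxy group, then Bouveault formylation with DMF; the arylmagnesium species should be too weakly basic to metalate the allenyl C–H, the ketal is inert, and the hemiaminal alkoxide collapses to the aldehyde on neutral work-up.

Step 7
Reactants: 10 4-[(4-methoxyphenyl)methoxy]-5-(2-methyl-1,3-dioxolan-2-yl)-2-(propa-1,2-dien-1-yloxy)benzaldehyde, 11 bis(pinacolato)diboron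
Product: 13 (2R,3R)-6-[(4-methoxyphenyl)methoxy]-5-(2-methyl-1,3-dioxolan-2-yl)-2-[1-(4,4,5,5-tetramethyl-1,3,2-dioxaborolan-2-yl)ethenyl]-2,3-dihydro-1-benzofuran-3-ol, via O-boryl ether 12 (not isolated)
Conditions: CuCl (5 mol%), (S,S)-Ph-BPE (6 mol%), NaOtBu (15 mol%), B2pin2 (1.2 equiv), THF, 0 °C to rt, slow addition of 10; aqueous NaHCO3 work-up
Reagents that add atoms: bis(pinacolato)diboron (compound 11), CC1(C)OB(OC1(C)C)B1OC(C)(C)C(C)(C)O1
Why: Proposed new method: a bisphosphine–copper boryl complex formed from CuCl, NaOtBu and B2pin2 should add across the terminal C=C of the allene anti to the aryloxy group, placing boron on the central carbon and giving a (Z)-γ-aryloxy-β-boryl allylcopper, whose oxygen-bearing γ-carbon then adds to the ortho aldehyde through a closed six-membered transition state before the copper alkoxide is borylated by B2pin2 to release 12 and regenerate the copper boryl. The closest known reaction type is the intermolecular copper-catalysed enantioselective borylative coupling of monosubstituted allenes with aldehydes and ketones via 2-boryl allylcopper intermediates, and tethering the aldehyde through the oxygen substituent of the allene has not been shown. The dihydrofuran ring closes in a 5-exo-trig mode as the C2–C3 bond forms. C2 and C3 arise in the same bond-forming event: their cis relationship should follow from the Z allylcopper geometry in the chair-like transition state, and their absolute configuration from the chiral bisphosphine, which selects the aldehyde face. The step needs borylcupration of the allene in preference to 1,2-addition of the copper boryl to the aldehyde, which the weakly electrophilic, ortho/para-dialkoxy-substituted aldehyde and the fast intramolecular capture should secure, and γ- rather than α-attack of the allyl unit, which the five- versus seven-membered ring size enforces.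

Step 8
Reactants: 13 (2R,3R)-6-[(4-methoxyphenyl)methoxy]-5-(2-methyl-1,3-dioxolan-2-yl)-2-[1-(4,4,5,5-tetramethyl-1,3,2-dioxaborolan-2-yl)ethenyl]-2,3-dihydro-1-benzofuran-3-ol
Product: 14 tert-butyl{[(2R,3R)-6-[(4-methoxyphenyl)methoxy]-5-(2-methyl-1,3-dioxolan-2-yl)-2-[1-(4,4,5,5-tetramethyl-1,3,2-dioxaborolan-2-yl)ethenyl]-2,3-dihydro-1-benzofuran-3-yl]oxy}dimethylsilane
Conditions: TBSCl (1.5 equiv), imidazole (3 equiv), DMAP (cat.), DMF, rt to 40 °C
Reagents that add atoms: tert-butyldimethylsilyl chloride, CC(C)(C)[Si](C)(C)Cl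
Why: Silyl ether formation on the only free hydroxyl, which masks the C3 alkoxide during the organolithium step and keeps the two oxygens distinguishable later.

Step 9
Reactants: 14 tert-butyl{[(2R,3R)-6-[(4-methoxyphenyl)methoxy]-5-(2-methyl-1,3-dioxolan-2-yl)-2-[1-(4,4,5,5-tetramethyl-1,3,2-dioxaborolan-2-yl)ethenyl]-2,3-dihydro-1-benzofuran-3-yl]oxy}dimethylsilane
Product: 17 2-[(2R,3R)-3-{[tert-butyl(dimethyl)silyl]oxy}-6-[(4-methoxyphenyl)methoxy]-5-(2-methyl-1,3-dioxolan-2-yl)-2,3-dihydro-1-benzofuran-2-yl]prop-2-en-1-ol, via chloromethyl borate complex 15 (not isolated), via allylboronate 16 (not isolated)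
Conditions: ClCH2I (2.5 equiv), n-BuLi (2.2 equiv), THF, −78 °C to rt; then NaBO3·4H2O, THF/H2O, rt
Reagents that add atoms: chloroiodomethane, ClCI; sodium perborate (NaBO3·4H2O), [Na+].[O-]OB=O
Why: Matteson homologation (chloromethyllithium made in situ adds to boron and the alkenyl group undergoes 1,2-migration with loss of chloride) followed by perborate oxidation of the allylboronate with retention of connectivity should give the primary allylic alcohol without touching the stereocentres.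

Step 10
Reactants: 17 2-[(2R,3R)-3-{[tert-butyl(dimethyl)silyl]oxy}-6-[(4-methoxyphenyl)methoxy]-5-(2-methyl-1,3-dioxolan-2-yl)-2,3-dihydro-1-benzofuran-2-yl]prop-2-en-1-ol
Product: 18 2-[(2R,3R)-3-{[tert-butyl(dimethyl)silyl]oxy}-6-[(4-methoxyphenyl)methoxy]-5-(2-methyl-1,3-dioxolan-2-yl)-2,3-dihydro-1-benzofuran-2-yl]prop-2-en-1-yl acetate
Conditions: Ac2O, pyridine, DMAP (cat.), CH2Cl2, 0 °C to rt
Reagents that add atoms: acetic anhydride, CC(=O)OC(C)=O
Why: DMAP-catalysed acetylation of the primary allylic alcohol, the only free hydroxyl.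

Step 11
Reactants: 18 2-[(2R,3R)-3-{[tert-butyl(dimethyl)silyl]oxy}-6-[(4-methoxyphenyl)methoxy]-5-(2-methyl-1,3-dioxolan-2-yl)-2,3-dihydro-1-benzofuran-2-yl]prop-2-en-1-yl acetate
Product: 19 2-[(2R,3R)-3-hydroxy-6-[(4-methoxyphenyl)methoxy]-5-(2-methyl-1,3-dioxolan-2-yl)-2,3-dihydro-1-benzofuran-2-yl]prop-2-en-1-yl acetate
Conditions: Bu4NF (1.5 equiv), AcOH (1.5 equiv), THF, 0 °C to rt
Reagents that add atoms: none
Why: Fluoride-mediated desilylation, buffered with acetic acid so that the liberated alkoxide is protonated before it can take up the acetate or trigger elimination.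

Step 12
Reactants: 19 2-[(2R,3R)-3-hydroxy-6-[(4-methoxyphenyl)methoxy]-5-(2-methyl-1,3-dioxolan-2-yl)-2,3-dihydro-1-benzofuran-2-yl]prop-2-en-1-yl acetate, 20 angelic acid [(2Z)-2-methylbut-2-enoic acid]
Product: 21 (2R,3R)-2-[3-(acetyloxy)prop-1-en-2-yl]-6-[(4-methoxyphenyl)methoxy]-5-(2-methyl-1,3-dioxolan-2-yl)-2,3-dihydro-1-benzofuran-3-yl (2Z)-2-methylbut-2-enoate
Conditions: angelic acid (3 equiv), 2,4,6-trichlorobenzoyl chloride (3 equiv), Et3N (3.3 equiv), toluene, rt; then 19, 75 °C (no DMAP)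
Reagents that add atoms: angelic acid (compound 20), C/C=C(/C)C(=O)O
Why: Yamaguchi-type esterification through the mixed 2,4,6-trichlorobenzoic anhydride without DMAP, the established way to acylate hindered secondary alcohols with angelic acid without Z-to-E isomerization; the C3–O bond is not broken, so configuration is retained.

Step 13
Reactants: 21 (2R,3R)-2-[3-(acetyloxy)prop-1-en-2-yl]-6-[(4-methoxyphenyl)methoxy]-5-(2-methyl-1,3-dioxolan-2-yl)-2,3-dihydro-1-benzofuran-3-yl (2Z)-2-methylbut-2-enoate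
Product: 22 (2R,3R)-5-acetyl-2-[3-(acetyloxy)prop-1-en-2-yl]-6-[(4-methoxyphenyl)methoxy]-2,3-dihydro-1-benzofuran-3-yl (2Z)-2-methylbut-2-enoate
Conditions: pyridinium p-toluenesulfonate (0.2 equiv), acetone/H2O (10:1), rt to 40 °C
Reagents that add atoms: water, O
Why: Acid-catalysed ketal hydrolysis; the dioxolane of an electron-rich aryl ketone should ionize far more readily than the benzylic angelate or the PMB ether, so a pyridinium salt in wet acetone should suffice.

Step 14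
Reactants: 22 (2R,3R)-5-acetyl-2-[3-(acetyloxy)prop-1-en-2-yl]-6-[(4-methoxyphenyl)methoxy]-2,3-dihydro-1-benzofuran-3-yl (2Z)-2-methylbut-2-enoate
Product: 23 (2R,3R)-5-acetyl-2-[3-(acetyloxy)prop-1-en-2-yl]-6-hydroxy-2,3-dihydro-1-benzofuran-3-yl (2Z)-2-methylbut-2-enoate (target CNP0323250.1)
Conditions: DDQ (1.5 equiv), CH2Cl2/pH 7 phosphate buffer (10:1), 0 °C to rt
Reagents that add atoms: none
Why: Oxidative PMB ether cleavage with DDQ under buffered, non-acidic conditions, chosen because the C3 ester is a para-oxygenated benzylic ester that would ionize in strong acid; the acetyl group deactivates the benzofuran ring toward over-oxidation.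

**Compound list**

1 | 2,4-dihydroxyacetophenone | CC(=O)c1ccc(O)cc1O | starting material
2 | 1-(5-bromo-2,4-dihydroxyphenyl)ethan-1-one | CC(=O)c1cc(Br)c(O)cc1O | intermediate
3 | 3-bromoprop-1-yne | BrCC#C | starting material
4 | 1-[5-bromo-2-hydroxy-4-(prop-2-yn-1-yloxy)phenyl]ethan-1-one | CC(=O)c1cc(Br)c(OCC#C)cc1O | intermediate
5 | 1-{5-bromo-2-[(4-methoxyphenyl)methoxy]-4-(prop-2-yn-1-yloxy)phenyl}ethan-1-one | CC(=O)c1cc(Br)c(OCC#C)cc1OCc2ccc(OC)cc2 | intermediate
6 | 2-{5-bromo-2-[(4-methoxyphenyl)methoxy]-4-(prop-2-yn-1-yloxy)phenyl}-2-methyl-1,3-dioxolane | CC1(OCCO1)c2cc(Br)c(OCC#C)cc2OCc3ccc(OC)cc3 | intermediate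
7 | 2-{5-bromo-2-[(4-methoxyphenyl)methoxy]-4-(propa-1,2-dien-1-yloxy)phenyl}-2-methyl-1,3-dioxolane | CC1(OCCO1)c2cc(Br)c(OC=C=C)cc2OCc3ccc(OC)cc3 | intermediate
8 | chloro{4-[(4-methoxyphenyl)methoxy]-5-(2-methyl-1,3-dioxolan-2-yl)-2-(propa-1,2-dien-1-yloxy)phenyl}magnesium (LiCl complex) | CC1(OCCO1)c2cc([Mg]Cl)c(OC=C=C)cc2OCc3ccc(OC)cc3 | intermediate (not isolated)
9 | chloromagnesium (dimethylamino){4-[(4-methoxyphenyl)methoxy]-5-(2-methyl-1,3-dioxolan-2-yl)-2-(propa-1,2-dien-1-yloxy)phenyl}methanolate | CC1(OCCO1)c2cc(C(O[Mg]Cl)N(C)C)c(OC=C=C)cc2OCc3ccc(OC)cc3 | intermediate (not isolated)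
10 | 4-[(4-methoxyphenyl)methoxy]-5-(2-methyl-1,3-dioxolan-2-yl)-2-(propa-1,2-dien-1-yloxy)benzaldehyde | CC1(OCCO1)c2cc(C=O)c(OC=C=C)cc2OCc3ccc(OC)cc3 | intermediate
11 | bis(pinacolato)diboron | CC1(C)OB(OC1(C)C)B1OC(C)(C)C(C)(C)O1 | starting material
12 | 2-{[(2R,3R)-6-[(4-methoxyphenyl)methoxy]-5-(2-methyl-1,3-dioxolan-2-yl)-2-[1-(4,4,5,5-tetramethyl-1,3,2-dioxaborolan-2-yl)ethenyl]-2,3-dihydro-1-benzofuran-3-yl]oxy}-4,4,5,5-tetramethyl-1,3,2-dioxaborolane | C=C(B1OC(C)(C)C(C)(C)O1)[C@H]2Oc3cc(OCc4ccc(OC)cc4)c(C5(C)OCCO5)cc3[C@H]2OB6OC(C)(C)C(C)(C)O6 | intermediate (not isolated)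
13 | (2R,3R)-6-[(4-methoxyphenyl)methoxy]-5-(2-methyl-1,3-dioxolan-2-yl)-2-[1-(4,4,5,5-tetramethyl-1,3,2-dioxaborolan-2-yl)ethenyl]-2,3-dihydro-1-benzofuran-3-ol | C=C(B1OC(C)(C)C(C)(C)O1)[C@H]2Oc3cc(OCc4ccc(OC)cc4)c(C5(C)OCCO5)cc3[C@H]2O | intermediate
14 | tert-butyl{[(2R,3R)-6-[(4-methoxyphenyl)methoxy]-5-(2-methyl-1,3-dioxolan-2-yl)-2-[1-(4,4,5,5-tetramethyl-1,3,2-dioxaborolan-2-yl)ethenyl]-2,3-dihydro-1-benzofuran-3-yl]oxy}dimethylsilane | C=C(B1OC(C)(C)C(C)(C)O1)[C@H]2Oc3cc(OCc4ccc(OC)cc4)c(C5(C)OCCO5)cc3[C@H]2O[Si](C)(C)C(C)(C)C | intermediate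
15 | lithium (chloromethyl){1-[(2R,3R)-3-{[tert-butyl(dimethyl)silyl]oxy}-6-[(4-methoxyphenyl)methoxy]-5-(2-methyl-1,3-dioxolan-2-yl)-2,3-dihydro-1-benzofuran-2-yl]ethenyl}(2,3-dimethylbutane-2,3-diolato)borate | [Li+].C=C([B-]1(CCl)OC(C)(C)C(C)(C)O1)[C@H]2Oc3cc(OCc4ccc(OC)cc4)c(C5(C)OCCO5)cc3[C@H]2O[Si](C)(C)C(C)(C)C | intermediate (not isolated)
16 | tert-butyl{[(2R,3R)-6-[(4-methoxyphenyl)methoxy]-5-(2-methyl-1,3-dioxolan-2-yl)-2-[3-(4,4,5,5-tetramethyl-1,3,2-dioxaborolan-2-yl)prop-1-en-2-yl]-2,3-dihydro-1-benzofuran-3-yl]oxy}dimethylsilane | C=C(CB1OC(C)(C)C(C)(C)O1)[C@H]2Oc3cc(OCc4ccc(OC)cc4)c(C5(C)OCCO5)cc3[C@H]2O[Si](C)(C)C(C)(C)C | intermediate (not isolated)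
17 | 2-[(2R,3R)-3-{[tert-butyl(dimethyl)silyl]oxy}-6-[(4-methoxyphenyl)methoxy]-5-(2-methyl-1,3-dioxolan-2-yl)-2,3-dihydro-1-benzofuran-2-yl]prop-2-en-1-ol | C=C(CO)[C@H]2Oc3cc(OCc4ccc(OC)cc4)c(C5(C)OCCO5)cc3[C@H]2O[Si](C)(C)C(C)(C)C | intermediate
18 | 2-[(2R,3R)-3-{[tert-butyl(dimethyl)silyl]oxy}-6-[(4-methoxyphenyl)methoxy]-5-(2-methyl-1,3-dioxolan-2-yl)-2,3-dihydro-1-benzofuran-2-yl]prop-2-en-1-yl acetate | C=C(COC(C)=O)[C@H]2Oc3cc(OCc4ccc(OC)cc4)c(C5(C)OCCO5)cc3[C@H]2O[Si](C)(C)C(C)(C)C | intermediate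
19 | 2-[(2R,3R)-3-hydroxy-6-[(4-methoxyphenyl)methoxy]-5-(2-methyl-1,3-dioxolan-2-yl)-2,3-dihydro-1-benzofuran-2-yl]prop-2-en-1-yl acetate | C=C(COC(C)=O)[C@H]2Oc3cc(OCc4ccc(OC)cc4)c(C5(C)OCCO5)cc3[C@H]2O | intermediate
20 | angelic acid, (2Z)-2-methylbut-2-enoic acid | C/C=C(/C)C(=O)O | starting material
21 | (2R,3R)-2-[3-(acetyloxy)prop-1-en-2-yl]-6-[(4-methoxyphenyl)methoxy]-5-(2-methyl-1,3-dioxolan-2-yl)-2,3-dihydro-1-benzofuran-3-yl (2Z)-2-methylbut-2-enoate | C=C(COC(C)=O)[C@H]2Oc3cc(OCc4ccc(OC)cc4)c(C5(C)OCCO5)cc3[C@H]2OC(=O)/C(C)=C\C | intermediate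
22 | (2R,3R)-5-acetyl-2-[3-(acetyloxy)prop-1-en-2-yl]-6-[(4-methoxyphenyl)methoxy]-2,3-dihydro-1-benzofuran-3-yl (2Z)-2-methylbut-2-enoate | C=C(COC(C)=O)[C@H]2Oc3cc(OCc4ccc(OC)cc4)c(C(C)=O)cc3[C@H]2OC(=O)/C(C)=C\C | intermediate
23 | (2R,3R)-5-acetyl-2-[3-(acetyloxy)prop-1-en-2-yl]-6-hydroxy-2,3-dihydro-1-benzofuran-3-yl (2Z)-2-methylbut-2-enoate | C=C(COC(C)=O)[C@H]1Oc2cc(O)c(C(C)=O)cc2[C@H]1OC(=O)/C(C)=C\C | target

**Step count**

Total: 14 steps. Longest linear sequence: 14 steps (1 to 23).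

**Steps most likely to fail**

1. Step 7 (proposed new method). The ring closure may proceed without useful facial or cis/trans control in the constrained tethered transition state, or the copper boryl may be diverted to borylation of the aldehyde so that the allylcopper never forms. Fallback with known reaction types, from 10 back to 13:
   - Platinum-catalysed diboration of the terminal allene C=C (Pt(dba)2, PCy3, B2pin2, toluene, 50 °C) would give the (Z)-allyl/alkenyl bis(boronate) aldehyde F1.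
   - Its allylboronate unit adds to the ortho aldehyde without catalyst through the closed chair transition state (intramolecular allylboration, 5-exo), which should give the racemic cis O-boryl ether F2 and, after aqueous work-up, the racemic cis alcohol F3.
   - Resolution: esterification with (S)-2-methoxy-2-phenylacetic acid (DCC, DMAP, CH2Cl2) gives the (2R,3R) ester F4 and the (2S,3S) ester F5, to be separated on silica.
   - Methanolysis of F4 (K2CO3, MeOH) returns 13.

2. Step 6. Bromine–magnesium exchange on the electron-rich ring may be too slow, or the organometallic may metalate the allenyl C–H, so that the aryl Grignard reagent does not form cleanly. Fallback that makes the aldehyde before the allene, from 6 back to 10: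
   - The alkyne C–H is first magnesiated (iPrMgCl, THF, 0 °C); bromine–lithium exchange (n-BuLi, −78 °C) and DMF at −78 °C then give the propargyl ether aldehyde F6.
   - NaBH4 (MeOH, 0 °C) gives the benzylic alcohol F7.
   - KOtBu (1.5 equiv, THF, rt) isomerizes the propargyl ether, with the alcohol protected as its potassium alkoxide, to the allenyl ether alcohol F8.
   - MnO2 (CH2Cl2, rt) oxidizes the benzylic alcohol to 10.

3. Step 12. The activated angeloyl group may isomerize from Z to E (tiglate) during acylation, or acylation of the hindered cis benzylic alcohol may stall. Fallback that builds the Z alkene on the ester, from 19 back to 21: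
   - DCC/DMAP esterification with 2-[bis(2,2,2-trifluoroethoxy)phosphoryl]propanoic acid gives the phosphonopropanoate F9.
   - Still–Gennari olefination with acetaldehyde (KN(SiMe3)2, 18-crown-6, THF, −78 °C) should give the Z-trisubstituted enoate 21.

**Further compounds**

F1 | step 7 | 2-{[(1Z)-2,3-bis(4,4,5,5-tetramethyl-1,3,2-dioxaborolan-2-yl)prop-1-en-1-yl]oxy}-4-[(4-methoxyphenyl)methoxy]-5-(2-methyl-1,3-dioxolan-2-yl)benzaldehyde | O=Cc1cc(C2(C)OCCO2)c(OCc3ccc(OC)cc3)cc1O/C=C(\CB4OC(C)(C)C(C)(C)O4)B5OC(C)(C)C(C)(C)O5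
F2 | step 7 | racemic cis O-boryl ether, (2R,3R) and (2S,3S) forms of compound 12 | C=C(B1OC(C)(C)C(C)(C)O1)[C@H]2Oc3cc(OCc4ccc(OC)cc4)c(C5(C)OCCO5)cc3[C@H]2OB6OC(C)(C)C(C)(C)O6.C=C(B1OC(C)(C)C(C)(C)O1)[C@@H]2Oc3cc(OCc4ccc(OC)cc4)c(C5(C)OCCO5)cc3[C@@H]2OB6OC(C)(C)C(C)(C)O6
F3 | step 7 | racemic cis alcohol, (2R,3R) and (2S,3S) forms of compound 13 | C=C(B1OC(C)(C)C(C)(C)O1)[C@H]2Oc3cc(OCc4ccc(OC)cc4)c(C5(C)OCCO5)cc3[C@H]2O.C=C(B1OC(C)(C)C(C)(C)O1)[C@@H]2Oc3cc(OCc4ccc(OC)cc4)c(C5(C)OCCO5)cc3[C@@H]2O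
F4 | step 7 | (2R,3R)-6-[(4-methoxyphenyl)methoxy]-5-(2-methyl-1,3-dioxolan-2-yl)-2-[1-(4,4,5,5-tetramethyl-1,3,2-dioxaborolan-2-yl)ethenyl]-2,3-dihydro-1-benzofuran-3-yl (2S)-2-methoxy-2-phenylacetate | C=C(B1OC(C)(C)C(C)(C)O1)[C@H]2Oc3cc(OCc4ccc(OC)cc4)c(C5(C)OCCO5)cc3[C@H]2OC(=O)[C@@H](OC)c6ccccc6
F5 | step 7 | (2S,3S)-6-[(4-methoxyphenyl)methoxy]-5-(2-methyl-1,3-dioxolan-2-yl)-2-[1-(4,4,5,5-tetramethyl-1,3,2-dioxaborolan-2-yl)ethenyl]-2,3-dihydro-1-benzofuran-3-yl (2S)-2-methoxy-2-phenylacetate | C=C(B1OC(C)(C)C(C)(C)O1)[C@@H]2Oc3cc(OCc4ccc(OC)cc4)c(C5(C)OCCO5)cc3[C@@H]2OC(=O)[C@@H](OC)c6ccccc6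
F6 | step 6 | 4-[(4-methoxyphenyl)methoxy]-5-(2-methyl-1,3-dioxolan-2-yl)-2-(prop-2-yn-1-yloxy)benzaldehyde | CC1(OCCO1)c2cc(C=O)c(OCC#C)cc2OCc3ccc(OC)cc3
F7 | step 6 | {4-[(4-methoxyphenyl)methoxy]-5-(2-methyl-1,3-dioxolan-2-yl)-2-(prop-2-yn-1-yloxy)phenyl}methanol | CC1(OCCO1)c2cc(CO)c(OCC#C)cc2OCc3ccc(OC)cc3
F8 | step 6 | {4-[(4-methoxyphenyl)methoxy]-5-(2-methyl-1,3-dioxolan-2-yl)-2-(propa-1,2-dien-1-yloxy)phenyl}methanol | CC1(OCCO1)c2cc(CO)c(OC=C=C)cc2OCc3ccc(OC)cc3
F9 | step 12 | (2R,3R)-2-[3-(acetyloxy)prop-1-en-2-yl]-6-[(4-methoxyphenyl)methoxy]-5-(2-methyl-1,3-dioxolan-2-yl)-2,3-dihydro-1-benzofuran-3-yl 2-[bis(2,2,2-trifluoroethoxy)phosphoryl]propanoate | C=C(COC(C)=O)[C@H]2Oc3cc(OCc4ccc(OC)cc4)c(C5(C)OCCO5)cc3[C@H]2OC(=O)C(C)P(=O)(OCC(F)(F)F)OCC(F)(F)F
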